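Assumption: atoms are numbered C1–C20 as in a head-to-tail geranylgeranyl chain (bromocyclohexanol ring C3–C8, cyclopentane C1–C2–C3–C8–C9, carbinol link C10, ring A C11–C15 plus C18), the presumed biogenesis is taken as bromonium-induced C3–C8 closure, aldol-type C1–C9 closure and bromonium-induced C15–C18 closure with oxygen capture at C11, and (R)-(−)-linalool of high ee is taken as commercial.

**Retrosynthetic overview**
1. Target 25 ⇐ diacetate 22: ring A is closed last by bromonium-induced C15–C18 cyclization of the 1,1-disubstituted alkene onto the prenyl group, the C11 cation being captured by the C10 acetate.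
2. 22 ⇐ keto aldehyde 19: cyclopentane by C1–C9 aldol, then 1,3-syn reduction at C10; 19 ⇐ lactone 13 + the vinyllithium from 6-methylhept-5-en-2-one (C11–C18 unit).
3. Lactone 11 ⇐ dihydrofuran 8: the bromocyclohexane (C3–C8) is closed first by a bromonium-induced cyclization ended by a C10→C9 hydride shift; C7 of linalool controls C3, C4 and C8.
4. 8 ⇐ (R)-linalool + allyl bromide (ring-closing metathesis) + vinylmagnesium bromide (C1).
5. Ring order: bromocyclohexane (with a temporary oxacycle) → cyclopentane → ring A.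

**Route**

Step 1
Reactants: 1 (R)-(−)-linalool; 2 allyl bromide
Product: 3 (3R)-3,7-dimethyl-3-(prop-2-en-1-yloxy)octa-1,6-diene
Conditions: NaH, Bu4NI (cat.), THF, 0 → 65 °C
Reagents that add atoms: none
Why: Williamson etherification of the tertiary alkoxide; the C7 stereocentre (R, from linalool) is not touched.

Step 2
Reactants: 3 (3R)-3,7-dimethyl-3-(prop-2-en-1-yloxy)octa-1,6-diene
Product: 4 (2R)-2-methyl-2-(4-methylpent-3-en-1-yl)-2,5-dihydrofuran
Conditions: second-generation Grubbs catalyst RuCl2(=CHPh)(PCy3)(H2IMes) (2 mol %), CH2Cl2 (0.05 M), 40 °C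
Reagents that add atoms: none
Why: Ring-closing metathesis of the two monosubstituted alkenes to the five-membered ring is much faster than metathesis at the trisubstituted alkene; C7 is unchanged.

Step 3
Reactants: 4 (2R)-2-methyl-2-(4-methylpent-3-en-1-yl)-2,5-dihydrofuran
Product: 5 (2E)-2-methyl-5-[(2R)-2-methyl-2,5-dihydrofuran-2-yl]pent-2-en-1-ol
Conditions: SeO2 (0.5 equiv), t-BuOOH, salicylic acid (cat.), CH2Cl2, 0 °C → rt
Reagents that add atoms: tert-butyl hydroperoxide, CC(C)(C)OO (oxygen relayed by selenium dioxide, O=[Se]=O)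
Why: Riley allylic oxidation (ene reaction then [2,3]-shift) attacks the more electron-rich trisubstituted alkene and gives the (E)-allylic alcohol, which fixes the alkene geometry needed later (C2 trans to C5).

Step 4
Reactants: 5 (2E)-2-methyl-5-[(2R)-2-methyl-2,5-dihydrofuran-2-yl]pent-2-en-1-ol
Product: 6 (2R)-2-[(3E)-5-bromo-4-methylpent-3-en-1-yl]-2-methyl-2,5-dihydrofuran
Conditions: CBr4, PPh3, CH2Cl2, 0 °C
Reagents that add atoms: tetrabromomethane, BrC(Br)(Br)Br
Why: Appel reaction converts the primary allylic alcohol into the bromide without allylic transposition or loss of the (E)-geometry.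

Step 5
Reactants: 6 (2R)-2-[(3E)-5-bromo-4-methylpent-3-en-1-yl]-2-methyl-2,5-dihydrofuran; 7 vinylmagnesium bromide
Product: 8 (2R)-2-methyl-2-[(3E)-4-methylhepta-3,6-dien-1-yl]-2,5-dihydrofuran
Conditions: Li2CuCl4 (5 mol %), THF, −78 → 0 °C
Reagents that add atoms: none
Why: Kochi-type copper-catalysed Grignard coupling substitutes the primary allylic bromide at the α-carbon (the γ-carbon is fully substituted), installing C1 as a vinyl group with the (E)-alkene retained.

Step 6
Reactants: 8 (2R)-2-methyl-2-[(3E)-4-methylhepta-3,6-dien-1-yl]-2,5-dihydrofuran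
Product: 10 (3aS,4S,5S,7aR)-5-bromo-4,7a-dimethyl-4-(prop-2-en-1-yl)octahydro-1-benzofuran-2-ol (lactol; both C2 epimers), via bicyclic oxocarbenium ion 9 (not isolated)
Conditions: Et2SBr·SbCl5Br (1.1 equiv), MeNO2, −25 °C, 5 min; then H2O
Reagents that add atoms: bromodiethylsulfonium bromopentachloroantimonate, CC[S+](Br)CC.Br[Sb-](Cl)(Cl)(Cl)(Cl)Cl; water, O
Why: Proposed new method: bromonium-induced 6-exo cation–olefin cyclization ended by a 1,2-hydride shift, in which Br+ (transferred reversibly from the sulfonium) adds to the most electron-rich trisubstituted alkene while the ring alkene attacks C3 through C8 on the chain-bearing face in a chair (C7–O axial, C7–Me equatorial to avoid a Me/Me 1,3-diaxial clash, Br equatorial, C3–Me axial), so C7 sets C3 (S), C4 (S) and C8 (S), and the C9 cation is quenched by hydride shift from C10 to oxocarbenium 9, hydrated on work-up; the closest known chemistry is halonium polyene cyclization with this reagent and the Prins–pinacol cascade.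

Step 7
Reactants: 10 (3aS,4S,5S,7aR)-5-bromo-4,7a-dimethyl-4-(prop-2-en-1-yl)octahydro-1-benzofuran-2-ol
Product: 11 (3aS,4S,5S,7aR)-5-bromo-4,7a-dimethyl-4-(prop-2-en-1-yl)hexahydro-1-benzofuran-2(3H)-one
Conditions: 2,2,6,6-tetramethylpiperidin-1-oxyl (TEMPO, 10 mol %), PhI(OAc)2, CH2Cl2, rt
Reagents that add atoms: none
Why: Oxoammonium oxidation of the lactol to the γ-lactone; the bromide, the alkene and all stereocentres are untouched.

Step 8
Reactants: 11 (3aS,4S,5S,7aR)-5-bromo-4,7a-dimethyl-4-(prop-2-en-1-yl)hexahydro-1-benzofuran-2(3H)-one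
Product: 13 (3aS,4S,5S,7aR)-5-bromo-4-(2,2-dimethoxyethyl)-4,7a-dimethylhexahydro-1-benzofuran-2(3H)-one, via lactone aldehyde 12 (not isolated)
Conditions: O3, CH2Cl2–MeOH, −78 °C; Me2S; then TsOH (cat.), MeOH, rt
Reagents that add atoms: methanol, CO (ozone, [O-][O+]=O, supplies the carbonyl oxygen of 12 only)
Why: Ozonolysis of the only alkene gives the C1 aldehyde, and acid-catalysed acetalization in the same pot masks it so that the organolithium of step 10 can attack only the lactone.

Step 9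
Reactants: 14 6-methylhept-5-en-2-one; 15 2,4,6-triisopropylbenzenesulfonohydrazide
Product: 16 N′-[(2E)-6-methylhept-5-en-2-ylidene]-2,4,6-triisopropylbenzenesulfonohydrazide
Conditions: MeOH, HCl (cat.), rt
Reagents that add atoms: none
Why: Hydrazone condensation gives the (E)-trisylhydrazone needed for a regioselective Shapiro reaction.

Step 10
Reactants: 16 N′-[(2E)-6-methylhept-5-en-2-ylidene]-2,4,6-triisopropylbenzenesulfonohydrazide; 13 (3aS,4S,5S,7aR)-5-bromo-4-(2,2-dimethoxyethyl)-4,7a-dimethylhexahydro-1-benzofuran-2(3H)-one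
Product: 19 2-[(1S,2S,3R,6S)-6-bromo-3-hydroxy-1,3-dimethyl-2-(7-methyl-3-methylidene-2-oxooct-6-en-1-yl)cyclohexyl]acetaldehyde (in equilibrium with its cyclic hemiketal), via vinyllithium 17 (not isolated), via acetal enone 18 (not isolated)
Conditions: 16, n-BuLi (2 equiv), THF–TMEDA, −78 → 0 °C; add 13, −78 °C; then 1 M HCl, THF, 0 °C → rt
Reagents that add atoms: water, O
Why: Shapiro reaction gives the less substituted vinyllithium, which adds once to the γ-lactone (the lithium hemiketal resists a second addition), and the acidic work-up hydrolyses the acetal; no stereocentre changes.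

Step 11
Reactants: 19 2-[(1S,2S,3R,6S)-6-bromo-3-hydroxy-1,3-dimethyl-2-(7-methyl-3-methylidene-2-oxooct-6-en-1-yl)cyclohexyl]acetaldehyde
Product: 20 1-[(1S,2R,3aS,4S,7R,7aS)-4-bromo-2,7-dihydroxy-3a,7-dimethyloctahydro-1H-inden-1-yl]-6-methyl-2-methylidenehept-5-en-1-one
Conditions: 1,8-diazabicyclo[5.4.0]undec-7-ene (DBU, 0.3 equiv), CH2Cl2, −20 → 0 °C
Reagents that add atoms: none
Why: Intramolecular aldol addition (5-exo, enolexo) from C9, the only enolizable position of the ketone, onto the C1 aldehyde under reversible conditions, which places the acyl group trans to C7 (C9 S) and the C1 hydroxyl cis to the acyl group, hydrogen-bonded and away from the angular methyl (C1 R).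

Step 12
Reactants: 20 1-[(1S,2R,3aS,4S,7R,7aS)-4-bromo-2,7-dihydroxy-3a,7-dimethyloctahydro-1H-inden-1-yl]-6-methyl-2-methylidenehept-5-en-1-one
Product: 21 (1S,2R,3aS,4S,7R,7aS)-4-bromo-1-[(1R)-1-hydroxy-6-methyl-2-methylidenehept-5-en-1-yl]-3a,7-dimethyloctahydro-1H-indene-2,7-diol
Conditions: Et2BOMe, NaBH4, THF–MeOH (4:1), −78 °C; then MeOH (boron removed by co-evaporation)
Reagents that add atoms: none
Why: Narasaka–Prasad reduction, in which the diethylboron chelate of the β-hydroxy ketone is attacked axially by external hydride to give the 1,3-syn diol (C10 R) and the chelation also enforces 1,2-reduction of the enone.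

Step 13
Reactants: 21 (1S,2R,3aS,4S,7R,7aS)-4-bromo-1-[(1R)-1-hydroxy-6-methyl-2-methylidenehept-5-en-1-yl]-3a,7-dimethyloctahydro-1H-indene-2,7-diol
Product: 22 (1R)-1-[(1S,2R,3aS,4S,7R,7aS)-2-acetoxy-4-bromo-7-hydroxy-3a,7-dimethyloctahydro-1H-inden-1-yl]-6-methyl-2-methylidenehept-5-en-1-yl acetate
Conditions: Ac2O, Et3N, 4-(dimethylamino)pyridine (DMAP, cat.), CH2Cl2, 0 °C → rt
Reagents that add atoms: acetic anhydride, CC(=O)OC(C)=O
Why: Acylation of the two secondary alcohols only (the tertiary C7 alcohol is inert), which removes them as nucleophiles and turns the C10 oxygen into a neighbouring group for the last cyclization.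

Step 14
Reactants: 22 (1R)-1-[(1S,2R,3aS,4S,7R,7aS)-2-acetoxy-4-bromo-7-hydroxy-3a,7-dimethyloctahydro-1H-inden-1-yl]-6-methyl-2-methylidenehept-5-en-1-yl acetate
Product: 25 (1S,2R,3aS,4S,7R,7aS)-4-bromo-1-{(R)-[(1R,4S)-4-bromo-1-hydroxy-3,3-dimethylcyclohexyl](hydroxy)methyl}-3a,7-dimethyloctahydro-1H-indene-2,7-diol (target), via acetoxonium ion 23 (not isolated), via hydroxy diacetate 24 (not isolated)
Conditions: N-bromosuccinimide (1.1 equiv), (R)-3,3′-bis(2,4,6-triisopropylphenyl)-1,1′-binaphthyl-2,2′-diyl N-triflylthiophosphoramide (10 mol %; antipode chosen to brominate the C14 Si face), toluene–CH2Cl2, −78 °C; then H2O; then K2CO3, MeOH, rt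
Reagents that add atoms: N-bromosuccinimide, O=C1CCC(=O)N1Br
Why: Proposed new method: catalyst-controlled bromonium-induced cyclization in which the chiral sulfur Lewis base delivers Br+ to one face of the prenyl alkene (C14 S), the 1,1-disubstituted alkene closes ring A through C18 in a chair with Br equatorial, and the C11 cation is captured from the axial face by the C10 acetate (C10 stays equatorial, so OH is cis to Br and C11 is R, C10 retained), after which hydrolysis and methanolysis free the tetraol; the closest known chemistry is Lewis-base-catalysed enantioselective bromocyclization of polyenes and Woodward–Prévost acetoxonium capture.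

**Compound list**

1 | (R)-(−)-linalool, (3R)-3,7-dimethylocta-1,6-dien-3-ol | CC(C)=CCC[C@@](C)(O)C=C | starting material
2 | allyl bromide | C=CCBr | starting material
3 | (3R)-3,7-dimethyl-3-(prop-2-en-1-yloxy)octa-1,6-diene | CC(C)=CCC[C@@](C)(OCC=C)C=C | intermediate
4 | (2R)-2-methyl-2-(4-methylpent-3-en-1-yl)-2,5-dihydrofuran | CC(C)=CCC[C@@]1(C)OCC=C1 | intermediate
5 | (2E)-2-methyl-5-[(2R)-2-methyl-2,5-dihydrofuran-2-yl]pent-2-en-1-ol | OC/C(C)=C/CC[C@@]1(C)OCC=C1 | intermediate
6 | (2R)-2-[(3E)-5-bromo-4-methylpent-3-en-1-yl]-2-methyl-2,5-dihydrofuran | BrC/C(C)=C/CC[C@@]1(C)OCC=C1 | intermediate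
7 | vinylmagnesium bromide | C=C[Mg]Br | starting material
8 | (2R)-2-methyl-2-[(3E)-4-methylhepta-3,6-dien-1-yl]-2,5-dihydrofuran | C=CC/C(C)=C/CC[C@@]1(C)OCC=C1 | intermediate
9 | (3aS,4S,5S,7aR)-5-bromo-4,7a-dimethyl-4-(prop-2-en-1-yl)-3a,4,5,6,7,7a-hexahydro-3H-1-benzofuran-1-ium (bromopentachloroantimonate salt) | C=CC[C@]3(C)[C@@H](Br)CC[C@@]2(C)[O+]=CC[C@H]23 | intermediate
10 | (3aS,4S,5S,7aR)-5-bromo-4,7a-dimethyl-4-(prop-2-en-1-yl)octahydro-1-benzofuran-2-ol (both C2 epimers) | C=CC[C@]3(C)[C@@H](Br)CC[C@@]2(C)OC(O)C[C@H]23 | intermediate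
11 | (3aS,4S,5S,7aR)-5-bromo-4,7a-dimethyl-4-(prop-2-en-1-yl)hexahydro-1-benzofuran-2(3H)-one | C=CC[C@]3(C)[C@@H](Br)CC[C@@]2(C)OC(=O)C[C@H]23 | intermediate
12 | 2-[(3aS,4S,5S,7aR)-5-bromo-4,7a-dimethyl-2-oxooctahydro-1-benzofuran-4-yl]acetaldehyde | O=CC[C@]3(C)[C@@H](Br)CC[C@@]2(C)OC(=O)C[C@H]23 | intermediate
13 | (3aS,4S,5S,7aR)-5-bromo-4-(2,2-dimethoxyethyl)-4,7a-dimethylhexahydro-1-benzofuran-2(3H)-one | COC(OC)C[C@]3(C)[C@@H](Br)CC[C@@]2(C)OC(=O)C[C@H]23 | intermediate
14 | 6-methylhept-5-en-2-one | CC(=O)CCC=C(C)C | starting material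
15 | 2,4,6-triisopropylbenzenesulfonohydrazide | CC(C)c1cc(C(C)C)c(S(=O)(=O)NN)c(C(C)C)c1 | starting material
16 | N′-[(2E)-6-methylhept-5-en-2-ylidene]-2,4,6-triisopropylbenzenesulfonohydrazide | CC(C)=CCC/C(C)=N/NS(=O)(=O)c1c(C(C)C)cc(C(C)C)cc1C(C)C | intermediate
17 | (6-methylhepta-1,5-dien-2-yl)lithium | [Li]C(=C)CCC=C(C)C | intermediate
18 | 1-[(1S,2S,3S,6R)-3-bromo-2-(2,2-dimethoxyethyl)-6-hydroxy-2,6-dimethylcyclohexyl]-7-methyl-3-methylideneoct-6-en-2-one (in equilibrium with its cyclic hemiketal) | COC(OC)C[C@]1(C)[C@@H](Br)CC[C@@](C)(O)[C@H]1CC(=O)C(=C)CCC=C(C)C | intermediate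
19 | 2-[(1S,2S,3R,6S)-6-bromo-3-hydroxy-1,3-dimethyl-2-(7-methyl-3-methylidene-2-oxooct-6-en-1-yl)cyclohexyl]acetaldehyde (in equilibrium with its cyclic hemiketal) | O=CC[C@]1(C)[C@@H](Br)CC[C@@](C)(O)[C@H]1CC(=O)C(=C)CCC=C(C)C | intermediate
20 | 1-[(1S,2R,3aS,4S,7R,7aS)-4-bromo-2,7-dihydroxy-3a,7-dimethyloctahydro-1H-inden-1-yl]-6-methyl-2-methylidenehept-5-en-1-one | C=C(CCC=C(C)C)C(=O)[C@@H]2[C@H](O)C[C@]3(C)[C@@H](Br)CC[C@@](C)(O)[C@@H]23 | intermediate
21 | (1S,2R,3aS,4S,7R,7aS)-4-bromo-1-[(1R)-1-hydroxy-6-methyl-2-methylidenehept-5-en-1-yl]-3a,7-dimethyloctahydro-1H-indene-2,7-diol | C=C(CCC=C(C)C)[C@H](O)[C@@H]2[C@H](O)C[C@]3(C)[C@@H](Br)CC[C@@](C)(O)[C@@H]23 | intermediate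
22 | (1R)-1-[(1S,2R,3aS,4S,7R,7aS)-2-acetoxy-4-bromo-7-hydroxy-3a,7-dimethyloctahydro-1H-inden-1-yl]-6-methyl-2-methylidenehept-5-en-1-yl acetate | C=C(CCC=C(C)C)[C@H](OC(C)=O)[C@@H]2[C@H](OC(C)=O)C[C@]3(C)[C@@H](Br)CC[C@@](C)(O)[C@@H]23 | intermediate
23 | spiro 2-methyl-1,3-dioxolan-2-ylium (acetoxonium) ion bridging O10 and O11 of the ring A-closed C1 acetate (succinimidate salt) | CC1(C)C[C@]4(O[C+](C)O[C@@H]4[C@@H]2[C@H](OC(C)=O)C[C@]3(C)[C@@H](Br)CC[C@@](C)(O)[C@@H]23)CC[C@@H]1Br | intermediate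
24 | (R)-[(1S,2R,3aS,4S,7R,7aS)-2-acetoxy-4-bromo-7-hydroxy-3a,7-dimethyloctahydro-1H-inden-1-yl][(1R,4S)-4-bromo-1-hydroxy-3,3-dimethylcyclohexyl]methyl acetate (its O11-acetyl isomer reacts on in the same way) | CC1(C)C[C@@](O)([C@H](OC(C)=O)[C@@H]2[C@H](OC(C)=O)C[C@]3(C)[C@@H](Br)CC[C@@](C)(O)[C@@H]23)CC[C@@H]1Br | intermediate
25 | (1S,2R,3aS,4S,7R,7aS)-4-bromo-1-{(R)-[(1R,4S)-4-bromo-1-hydroxy-3,3-dimethylcyclohexyl](hydroxy)methyl}-3a,7-dimethyloctahydro-1H-indene-2,7-diol (CNP0144982.1) | CC1(C)C[C@@](O)([C@H](O)[C@@H]2[C@H](O)C[C@]3(C)[C@@H](Br)CC[C@@](C)(O)[C@@H]23)CC[C@@H]1Br | target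

**Totals**

Total step count: 14. Longest linear sequence: 13 steps (steps 1–8 and 10–14, from (R)-linalool); step 9 is a one-step side branch.

**The three steps most likely to fail**

Step 6. The ring alkene of the dihydrofuran is a weak π-nucleophile, the ether oxygen sits where it can intercept the C3 cation, and a bromonium ion formed irreversibly on the wrong alkene face cannot use the favoured chair. Fallback: set out from 8 and fix the bromine configuration before the ring closure. Shi epoxidation (D-fructose-derived ketone or its antipode, KHSO5, buffered MeCN) of the trisubstituted alkene gives (2R)-2-methyl-2-{2-[(2R,3R)-3-methyl-3-(prop-2-en-1-yl)oxiran-2-yl]ethyl}-2,5-dihydrofuran F1. Li2NiBr4 in THF opens it at the secondary carbon with inversion to (4R,5S)-5-bromo-4-methyl-7-[(2R)-2-methyl-2,5-dihydrofuran-2-yl]hept-1-en-4-ol F2. Ionization of the tertiary alcohol (hexafluoropropan-2-ol, TfOH cat., 0 °C) then generates only the matched bromonium ion, with no electrophilic bromine reagent present. Ring closure and hydride shift follow as before, and the route is rejoined at lactol 10.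

Step 14. The prenyl alkene is remote from every stereocentre, so the C14 configuration rests entirely on the chiral catalyst, and the acetate capture at C11 is untested on this ring. Fallback: set out from 22 and replace catalyst control by a reagent-controlled epoxidation. Shi epoxidation of the C14=C15 alkene (the deactivated 1,1-disubstituted allylic acetate alkene is left alone) gives (1R)-1-[(1S,2R,3aS,4S,7R,7aS)-2-acetoxy-4-bromo-7-hydroxy-3a,7-dimethyloctahydro-1H-inden-1-yl]-2-{2-[(2R)-3,3-dimethyloxiran-2-yl]ethyl}prop-2-en-1-yl acetate F3. Li2NiBr4 opens it at C14 with inversion to (1R,5S)-1-[(1S,2R,3aS,4S,7R,7aS)-2-acetoxy-4-bromo-7-hydroxy-3a,7-dimethyloctahydro-1H-inden-1-yl]-5-bromo-6-hydroxy-6-methyl-2-methylideneheptyl acetate F4. Acid ionization of the tertiary alcohol in hexafluoropropan-2-ol gives the enantiopure bromonium ion, which cyclizes and is captured by the C10 acetate; aqueous work-up rejoins the route at 24, and the methanolysis of step 14 follows.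

Step 11. Keto aldehyde 19 carries a reactive α-methylene ketone, and the aldol adduct can dehydrate or the enone can undergo Michael addition under base.

**Further compounds**

F1 | step 6 | (2R)-2-methyl-2-{2-[(2R,3R)-3-methyl-3-(prop-2-en-1-yl)oxiran-2-yl]ethyl}-2,5-dihydrofuran | C=CC[C@@]1(C)O[C@@H]1CC[C@@]2(C)OCC=C2
F2 | step 6 | (4R,5S)-5-bromo-4-methyl-7-[(2R)-2-methyl-2,5-dihydrofuran-2-yl]hept-1-en-4-ol | C=CC[C@](O)(C)[C@@H](Br)CC[C@@]1(C)OCC=C1
F3 | step 14 | (1R)-1-[(1S,2R,3aS,4S,7R,7aS)-2-acetoxy-4-bromo-7-hydroxy-3a,7-dimethyloctahydro-1H-inden-1-yl]-2-{2-[(2R)-3,3-dimethyloxiran-2-yl]ethyl}prop-2-en-1-yl acetate | CC1(C)O[C@@H]1CCC(=C)[C@H](OC(C)=O)[C@@H]2[C@H](OC(C)=O)C[C@]3(C)[C@@H](Br)CC[C@@](C)(O)[C@@H]23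
F4 | step 14 | (1R,5S)-1-[(1S,2R,3aS,4S,7R,7aS)-2-acetoxy-4-bromo-7-hydroxy-3a,7-dimethyloctahydro-1H-inden-1-yl]-5-bromo-6-hydroxy-6-methyl-2-methylideneheptyl acetate | CC(C)(O)[C@@H](Br)CCC(=C)[C@H](OC(C)=O)[C@@H]2[C@H](OC(C)=O)C[C@]3(C)[C@@H](Br)CC[C@@](C)(O)[C@@H]23
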